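**Retrosynthetic overview**
- The strategy rests on ring A (C4a, C5, C6, C7, C8, C8a): a phloroglucinol whose 5-OH, 7-OMe and 8-prenyl groups map onto the ester carbon, the 3-methoxy carbon and the prenylated terminus of an acetoacetate-derived 1,1,3-trioxygenated diene, with C4a=C8a as the dienophile.
- Disconnection 1: C4a–C5 and C8–C8a, by [4+2] benzannulation of that diene onto the C5=C6 bond of an (S)-2-aryl-5-sulfinyl-2,3-dihydropyran-4-one, followed by loss of benzenesulfenic acid and methanol.
- Disconnection 2: the dihydropyranone (ring C) by catalytic asymmetric hetero-Diels–Alder reaction of MOM-protected 4-hydroxybenzaldehyde (ring B) with 1-methoxy-3-(trimethylsilyloxy)butadiene, which sets C2; sulfur is then put on C5 and oxidised.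
- Disconnection 3: the diene from methyl acetoacetate by γ-prenylation, O-methylation and O-silylation.
- Ring order: ring B is bought, ring C is made first (step 2), ring A last (step 8); MOM removal ends the route.

Key step: step 8

Assumption: the Ti(OiPr)4/(S)-BINOL catalyst is assumed to direct attack to the Si face of the aryl aldehyde, as expected by analogy with titanium–BINOL allylation and Mukaiyama aldol additions to aromatic aldehydes, which gives S at C2; if the opposite sense is found, (R)-BINOL is used. The sulfoxide is carried as both sulfur epimers because sulfur is lost in the key step.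

**Route**

Step 1
Reactants: 1 4-hydroxybenzaldehyde
Product: 2 4-(methoxymethoxy)benzaldehyde
Conditions: MOMCl, iPr2NEt, CH2Cl2, 0 °C → rt
Reagents that add atoms: chloromethyl methyl ether (MOMCl), COCCl
Why: O-alkylation of the phenol by the α-chloro ether (Williamson-type acetal protection) leaves the aldehyde untouched.

Step 2
Reactants: 2 4-(methoxymethoxy)benzaldehyde; 3 (E)-1-methoxy-3-(trimethylsilyloxy)buta-1,3-diene
Product: 5 (2S)-2-[4-(methoxymethoxy)phenyl]-2,3-dihydro-4H-pyran-4-one, via silyl aldol adduct 4 (not isolated)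
Conditions: Ti(OiPr)4 (10 mol %), (S)-BINOL (20 mol %), 4 Å MS, Et2O, −20 °C; then TFA (cat.), CH2Cl2, 0 °C, short contact
Reagents that add atoms: none
Why: Catalytic enantioselective hetero-Diels–Alder reaction in its Mukaiyama aldol/cyclisation mode, in which the titanium–BINOL-bound aldehyde should be attacked on its Si face by the diene terminus (setting C2 as S) and acid then closes the ring with loss of methanol and the silyl group.

Step 3
Reactants: 5 (2S)-2-[4-(methoxymethoxy)phenyl]-2,3-dihydro-4H-pyran-4-one
Product: 7 (2S)-2-[4-(methoxymethoxy)phenyl]-5-(phenylsulfanyl)-2,3-dihydro-4H-pyran-4-one, via chloro sulfide adduct 6 (not isolated)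
Conditions: PhSCl (1.1 equiv), CH2Cl2, −78 → 0 °C; then Et3N, 0 °C → rt
Reagents that add atoms: benzenesulfenyl chloride, ClSc1ccccc1
Why: Sulfenyl chloride addition–dehydrochlorination on the enol-ether C5=C6 bond, in which sulfur bonds to the nucleophilic C5, chloride to the oxygen-stabilised C6, and amine-induced loss of HCl restores the conjugated enone without touching C2.

Step 4
Reactants: 7 (2S)-2-[4-(methoxymethoxy)phenyl]-5-(phenylsulfanyl)-2,3-dihydro-4H-pyran-4-one
Product: 8 (2S)-2-[4-(methoxymethoxy)phenyl]-5-(phenylsulfinyl)-2,3-dihydro-4H-pyran-4-one (both sulfur epimers)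
Conditions: mCPBA (1.0 equiv), CH2Cl2, −78 → −40 °C
Reagents that add atoms: 3-chloroperoxybenzoic acid (mCPBA), O=C(OO)c1cccc(Cl)c1
Why: Chemoselective sulfide-to-sulfoxide oxidation by one equivalent of peracid at low temperature, the electron-poor alkene being inert and the sulfur configuration being irrelevant.

Step 5
Reactants: 9 methyl acetoacetate; 10 prenyl bromide (1-bromo-3-methylbut-2-ene)
Product: 12 methyl 7-methyl-3-oxooct-6-enoate, via acetoacetate dianion 11 (not isolated)
Conditions: NaH, THF, 0 °C; n-BuLi, 0 °C; then 10, 0 °C → rt; aq. HCl quench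
Reagents that add atoms: none
Why: γ-Alkylation of the acetoacetate dianion, whose more basic terminal carbanion displaces the allylic bromide in an SN2 reaction.

Step 6
Reactants: 12 methyl 7-methyl-3-oxooct-6-enoate
Product: 13 methyl (2E)-3-methoxy-7-methylocta-2,6-dienoate
Conditions: HC(OMe)3 (neat), p-TsOH·H2O (cat.), rt; then distillation
Reagents that add atoms: trimethyl orthoformate, COC(OC)OC
Why: Acid-catalysed ketalisation by the orthoester and loss of methanol (enol ether formation) gives the conjugated β-methoxy enoate as its thermodynamically favoured E isomer, the remote trisubstituted alkene being inert to catalytic sulfonic acid at room temperature.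

Step 7
Reactants: 13 methyl (2E)-3-methoxy-7-methylocta-2,6-dienoate
Product: 15 1,3-dimethoxy-7-methyl-1-(trimethylsilyloxy)octa-1,3,6-triene, via lithium dienolate 14 (not isolated)
Conditions: LiN(iPr)2 (LDA, 1.1 equiv), THF, −78 °C; TMSCl, −78 °C → rt; evaporation, hexane, filtration under argon; used at once
Reagents that add atoms: chlorotrimethylsilane, C[Si](C)(C)Cl
Why: Kinetic γ-deprotonation of the β-methoxy enoate to the extended dienolate and O-silylation (silyl ketene acetal formation), expected to give mainly the 3Z isomer that places the prenyl group outside the s-cis diene.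

Step 8
Reactants: 8 (2S)-2-[4-(methoxymethoxy)phenyl]-5-(phenylsulfinyl)-2,3-dihydro-4H-pyran-4-one; 15 1,3-dimethoxy-7-methyl-1-(trimethylsilyloxy)octa-1,3,6-triene (2.5 equiv)
Product: 18 (2S)-5-hydroxy-7-methoxy-2-[4-(methoxymethoxy)phenyl]-8-(3-methylbut-2-enyl)chroman-4-one, via sulfinyl cycloadduct 16 (not isolated), via aryl silyl ether 17 (not isolated)
Conditions: PhMe, −20 °C → rt; then 80 °C; then moist SiO2, CH2Cl2, rt
Reagents that add atoms: none
Why: Proposed new method: the electron-rich, prenyl-bearing C4 terminus of diene 15 should bond to the β-carbon C6 of the doubly activated sulfinyl enone 8 while the ketene-acetal carbon C1 bonds to the sulfinyl-bearing C5, either as a concerted asynchronous [4+2] cycloaddition or as a Mukaiyama–Michael addition followed by 6-(enolexo)-exo-trig closure onto the oxocarbenium carbon, in both cases closing the six-membered carbocycle of 16 (ring A) through the C8–C8a and C4a–C5 bonds (flavanone numbering). A suprafacial addition leaves the sulfinyl group and H-8a cis, so thermal syn-elimination of benzenesulfenic acid restores C4a=C8a, 1,4-loss of methanol aromatises ring A to silyl ether 17, and moist silica frees the chelated 5-OH. The closest known reaction type is the Diels–Alder/aromatisation of 3-sulfinylchromones, 3-acylchromones and haloquinones with 1,1,3-trioxygenated dienes; neither a monocyclic 5-sulfinyl-2,3-dihydropyranone as dienophile nor a 4-allyl-substituted diene of this kind has been used in that role. No new stereocentre survives, because the centres formed transiently at C4a, C5, C8 and C8a and the sulfur centre are all erased, so facial selectivity is irrelevant and C2, which cannot ionise or enolise under these neutral conditions, is carried through. The step needs regioselectivity (prenyl carbon to C8a, not C4a) and chemoselectivity for C5=C6 over the ketone, and both should follow from the polarisation of the push–pull diene (largest HOMO coefficient at C4) and of the sulfinyl enone (largest LUMO coefficient at C6), the sulfoxide acting as activator and traceless leaving group.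

Step 9
Reactants: 18 (2S)-5-hydroxy-7-methoxy-2-[4-(methoxymethoxy)phenyl]-8-(3-methylbut-2-enyl)chroman-4-one
Product: 19 Mundulea flavanone B, (2S)-5-hydroxy-2-(4-hydroxyphenyl)-7-methoxy-8-(3-methylbut-2-enyl)chroman-4-one
Conditions: HCl (1.25 M in MeOH), rt → 40 °C
Reagents that add atoms: none
Why: Acid-catalysed transacetalisation cleaves the MOM ether, while the prenyl group (flanked by OMe and the ring oxygen, with no free ortho hydroxyl to cyclise onto) and the C2 centre (scrambled only by base-promoted ring opening to the chalcone) should survive.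

**Compound list**
1 | 4-hydroxybenzaldehyde | O=Cc1ccc(O)cc1 | starting material
2 | 4-(methoxymethoxy)benzaldehyde | COCOc1ccc(C=O)cc1 | intermediate
3 | (E)-1-methoxy-3-(trimethylsilyloxy)buta-1,3-diene | CO/C=C/C(=C)O[Si](C)(C)C | starting material
4 | (1E,5S)-1-methoxy-5-[4-(methoxymethoxy)phenyl]-5-(trimethylsilyloxy)pent-1-en-3-one (silyl aldol adduct) | CO/C=C/C(=O)C[C@H](O[Si](C)(C)C)c1ccc(OCOC)cc1 | intermediate
5 | (2S)-2-[4-(methoxymethoxy)phenyl]-2,3-dihydro-4H-pyran-4-one | O1[C@H](c2ccc(OCOC)cc2)CC(=O)C=C1 | intermediate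
6 | (2S)-6-chloro-2-[4-(methoxymethoxy)phenyl]-5-(phenylsulfanyl)tetrahydro-4H-pyran-4-one (pyranone numbering; mixture at C5 and C6) | O1[C@H](c2ccc(OCOC)cc2)CC(=O)C(Sc2ccccc2)C1Cl | intermediate
7 | (2S)-2-[4-(methoxymethoxy)phenyl]-5-(phenylsulfanyl)-2,3-dihydro-4H-pyran-4-one | O1[C@H](c2ccc(OCOC)cc2)CC(=O)C(Sc2ccccc2)=C1 | intermediate
8 | (2S)-2-[4-(methoxymethoxy)phenyl]-5-(phenylsulfinyl)-2,3-dihydro-4H-pyran-4-one (both sulfur epimers) | O1[C@H](c2ccc(OCOC)cc2)CC(=O)C(S(=O)c2ccccc2)=C1 | intermediate
9 | methyl acetoacetate | COC(=O)CC(C)=O | starting material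
10 | prenyl bromide (1-bromo-3-methylbut-2-ene) | CC(C)=CCBr | starting material
11 | sodium lithium dianion of methyl acetoacetate | [Na+].[Li+].COC([O-])=CC([O-])=C | intermediate
12 | methyl 7-methyl-3-oxooct-6-enoate | COC(=O)CC(=O)CCC=C(C)C | intermediate
13 | methyl (2E)-3-methoxy-7-methylocta-2,6-dienoate | CO/C(CCC=C(C)C)=C/C(=O)OC | intermediate
14 | lithium dienolate of 13 | [Li+].COC([O-])=CC(OC)=CCC=C(C)C | intermediate
15 | 1,3-dimethoxy-7-methyl-1-(trimethylsilyloxy)octa-1,3,6-triene (diene geometry not fixed) | COC(O[Si](C)(C)C)=CC(OC)=CCC=C(C)C | intermediate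
16 | (2S)-5,7-dimethoxy-2-[4-(methoxymethoxy)phenyl]-8-(3-methylbut-2-enyl)-4a-(phenylsulfinyl)-5-(trimethylsilyloxy)-2,3,4a,5,8,8a-hexahydro-4H-chromen-4-one (mixture at C4a, C5, C8, C8a and sulfur) | O1[C@H](c2ccc(OCOC)cc2)CC(=O)C2(S(=O)c3ccccc3)C1C(CC=C(C)C)C(OC)=CC2(OC)O[Si](C)(C)C | intermediate
17 | (2S)-7-methoxy-2-[4-(methoxymethoxy)phenyl]-8-(3-methylbut-2-enyl)-5-(trimethylsilyloxy)chroman-4-one | COc1cc(O[Si](C)(C)C)c2c(c1CC=C(C)C)O[C@H](c1ccc(OCOC)cc1)CC2=O | intermediate
18 | (2S)-5-hydroxy-7-methoxy-2-[4-(methoxymethoxy)phenyl]-8-(3-methylbut-2-enyl)chroman-4-one | COc1cc(O)c2c(c1CC=C(C)C)O[C@H](c1ccc(OCOC)cc1)CC2=O | intermediate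
19 | Mundulea flavanone B, (2S)-5-hydroxy-2-(4-hydroxyphenyl)-7-methoxy-8-(3-methylbut-2-enyl)chroman-4-one | COc1cc(O)c2c(c1CC=C(C)C)O[C@H](c1ccc(O)cc1)CC2=O | target

**Step count**
Total: 9 steps. Longest linear sequence: 6 steps (steps 1, 2, 3, 4, 8, 9); the diene branch (steps 5–7) joins at step 8.

**Steps most likely to fail**

1. Step 8 (key benzannulation). The addition may stop at the open-chain Michael stage, and the pyranone ring may open by β-elimination of O1 from that adduct. The hindered, prenyl-substituted diene terminus may also be protodesilylated faster than it adds. Fallback, using known flavanone chemistry, sets out from 2 and comes back at 19.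
 - Commercial 1-(2,6-dihydroxy-4-methoxyphenyl)ethanone F1 is C-prenylated with 10 (aq. KOH) to 1-[2,6-dihydroxy-4-methoxy-3-(3-methylbut-2-enyl)phenyl]ethanone F2; the symmetry of F1 makes the site unambiguous.
 - The less hindered hydroxyl, remote from the prenyl group, is etherified (MOMCl, iPr2NEt) to 1-[2-hydroxy-4-methoxy-6-(methoxymethoxy)-3-(3-methylbut-2-enyl)phenyl]ethanone F3, the regioisomeric ether being removed by chromatography.
 - Claisen–Schmidt condensation of F3 with 2 (KOH, EtOH, rt) should give the (E)-2'-hydroxychalcone F4.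
 - Oxa-Michael ring closure (NaOAc, EtOH, reflux) should give the racemic 5,4'-bis-MOM 8-prenylflavanone F5.
 - Noyori-type asymmetric transfer hydrogenation as a kinetic resolution (RuCl[(R,R)-TsDPEN](p-cymene), HCO2H/Et3N; the catalyst antipode that consumes the 2R enantiomer) should leave the (2S)-bis-MOM flavanone F6, while the 2R enantiomer is reduced to the (2R,4R)-cis-flavan-4-ol F7 and separated.
 - Treatment of F6 with HCl in MeOH, as in step 9, removes both MOM groups and gives 19.

2. Step 3 (C5 sulfenylation). Electrophilic attack on the push–pull alkene may be sluggish, so that sulfenylation of the electron-rich aryl ring or acid-induced loss of the MOM group competes. Fallback sets out from 5 and comes back at 7.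
 - α-Iodination of the enone (I2, pyridine, CH2Cl2, rt) should give (2S)-5-iodo-2-[4-(methoxymethoxy)phenyl]-2,3-dihydro-4H-pyran-4-one F8.
 - Pd(PPh3)4-catalysed C–S cross-coupling of F8 with tributyl(phenylthio)stannane (PhMe, 100 °C) works under neutral conditions, without free thiolate, and should give 7.

3. Step 2 (asymmetric hetero-Diels–Alder). Enantioselectivity may be insufficient with the electron-rich aldehyde, or the MOM ether may be cleaved during the acid-induced ring closure. Fallback sets out from 2 and comes back at 5.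
 - The diisopinocampheylboron enolate of (E)-4-chlorobut-3-en-2-one (Ipc2BCl, iPr2NEt, Et2O, −78 °C; the Ipc antipode chosen to give the S carbinol, to be assigned by Mosher ester analysis) is added to 2 in a reagent-controlled aldol reaction, giving (1E,5S)-1-chloro-5-hydroxy-5-[4-(methoxymethoxy)phenyl]pent-1-en-3-one F9.
 - Non-acidic addition–elimination ring closure (TMSOTf, iPr2NEt, CH2Cl2, −78 °C) gives 5, whose enantiomeric purity can be raised by crystallisation at the stage of 5 or 7.

Further compounds
F1 | step 8 | 1-(2,6-dihydroxy-4-methoxyphenyl)ethanone (purchased) | CC(=O)c1c(O)cc(OC)cc1O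
F2 | step 8 | 1-[2,6-dihydroxy-4-methoxy-3-(3-methylbut-2-enyl)phenyl]ethanone | CC(=O)c1c(O)cc(OC)c(CC=C(C)C)c1O
F3 | step 8 | 1-[2-hydroxy-4-methoxy-6-(methoxymethoxy)-3-(3-methylbut-2-enyl)phenyl]ethanone | CC(=O)c1c(OCOC)cc(OC)c(CC=C(C)C)c1O
F4 | step 8 | (E)-1-[2-hydroxy-4-methoxy-6-(methoxymethoxy)-3-(3-methylbut-2-enyl)phenyl]-3-[4-(methoxymethoxy)phenyl]prop-2-en-1-one | COCOc1ccc(/C=C/C(=O)c2c(OCOC)cc(OC)c(CC=C(C)C)c2O)cc1
F5 | step 8 | racemic 7-methoxy-5-(methoxymethoxy)-2-[4-(methoxymethoxy)phenyl]-8-(3-methylbut-2-enyl)chroman-4-one | COc1cc(OCOC)c2c(c1CC=C(C)C)OC(c1ccc(OCOC)cc1)CC2=O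
F6 | step 8 | (2S)-7-methoxy-5-(methoxymethoxy)-2-[4-(methoxymethoxy)phenyl]-8-(3-methylbut-2-enyl)chroman-4-one | COc1cc(OCOC)c2c(c1CC=C(C)C)O[C@H](c1ccc(OCOC)cc1)CC2=O
F7 | step 8 | (2R,4R)-7-methoxy-5-(methoxymethoxy)-2-[4-(methoxymethoxy)phenyl]-8-(3-methylbut-2-enyl)chroman-4-ol | COc1cc(OCOC)c2c(c1CC=C(C)C)O[C@@H](c1ccc(OCOC)cc1)C[C@H]2O
F8 | step 3 | (2S)-5-iodo-2-[4-(methoxymethoxy)phenyl]-2,3-dihydro-4H-pyran-4-one | O1[C@H](c2ccc(OCOC)cc2)CC(=O)C(I)=C1
F9 | step 2 | (1E,5S)-1-chloro-5-hydroxy-5-[4-(methoxymethoxy)phenyl]pent-1-en-3-one | O=C(/C=C/Cl)C[C@H](O)c1ccc(OCOC)cc1
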